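The earlier runs and the new flask stem from a simulated flask with constants of no real substance, and the scatter is random.

The vessel is closed and stirred, and the next charge is substrate with free catalyst at the usual level. The choice is the temperature programme: whether to heat at all.

in all of them: free catalyst 1.2 mM
- south: substrate 0.070 M; temperature −5 °C; run made earlier
- west: substrate 0.11 M; temperature 25 °C; run made earlier
- dawn: substrate 0.050 M; at 50 °C until 40 min, from then on at 0 °C; time 2.0 h
- spring: substrate 0.050 M; temperature 0 °C; time 2.0 h
- autumn: substrate 0.050 M; temperature 50 °C; time 2.0 h
- noon: substrate 0.050 M; temperature 25 °C; time 2.0 h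

- south (time / min: target / %): 4.00: 4.7; 12.0: 12.3; 20.0: 17.7; 30.0: 23.6; 40.0: 28.5; 60.0: 35.5; 80.0: 41.1
- west (time / min: target / %): 1.33: 11.3; 4.00: 25.5; 6.00: 31.7; 8.00: 36.3; 12.0: 43.2; 20.0: 49.4; 25.0: 52.2

(scatter of a reading: 0.3 percentage points)

- the best flask by amount of target, in percent of the substrate charged; "all alike" if 1.5 percentage points covers them all (dawn / spring / autumn / noon / all alike)
- amount of target at the end, in percent of the substrate charged, dawn
- amount of target at the end, in percent of the substrate charged, spring
- amount of target at the end, in percent of the substrate charged, autumn
- amount of target at the end, in percent of the substrate charged, noon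

- a reading or a percentage of target counts all its forms, free or not

I reckon with one quantity, the opening constant: the fraction of the remaining substrate that becomes target per minute at the start of a flask, a pseudo-first-order constant for this catalyst charge. I assume it doesn't depend on the substrate charge. The first reading of the west run gives 0.0902 min⁻¹ at 25 °C, and that of the south run gives 0.0120 min⁻¹ at −5 °C. As a reading, that is an activation energy of 44.6 kJ mol⁻¹. Carried to 50 °C, the opening constant is 0.363 min⁻¹, and at 0 °C it is 0.0174 min⁻¹.

So 2.0 h holds about 15.6 half-lives at noon's temperature but 3.01 at spring's, and a half-life in autumn would be 1.91 min. Noon therefore has time enough without heat. The west run warns me, though: at 25.0 min the opening constant promises 89.5 %, yet the reading is 52.2 %, less than that. And 50 °C stands beyond both runs. Heat buys speed that noon doesn't need, so I would charge noon.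

The forecast differs and names dawn, with dawn 62 % (56 % to 68 %), spring 60 % (53 % to 65 %), autumn 44 % (35 % to 50 %) and noon 58 % (55 % to 61 %). Its ground is that “the straight line favours equilibrium”.

The flasks give dawn 33.7 %, spring 54.8 %, autumn 33.7 % and noon 57.9 %, so the best is noon.

    crystals ⇌ target, rate k1*(cs1 - [target]) while solid is left; crystals form when [target] > cs1 (solubility = 6.60 mM, k = 0.420 min⁻¹)
    2 free catalyst → spent catalyst (k = 74.0 M⁻¹ min⁻¹, Ea = 42.0 kJ mol⁻¹)
    substrate → side product (k = 0.0250 min⁻¹, Ea = 96.0 kJ mol⁻¹)
    substrate + free catalyst → free catalyst + target (k = 83.0 M⁻¹ min⁻¹, Ea = 46.0 kJ mol⁻¹)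
    (constants at 25 °C)

The main reason for autumn's low figure is the reaction of substrate to side product: without it, autumn ends at 93.8 % of target instead of 33.7 %. At 50 °C the constant of that side step is 0.500 min⁻¹, larger than my opening constant of 0.363 min⁻¹, so by my reckoning substrate at the start of autumn goes faster to side product than to target. Dawn ends level with autumn, its substrate at 0 % by the change of temperature.

In the neighbour flask, autumn with 0.0030 M of free catalyst, the opening constant, if it goes with the catalyst charge, scales to 0.907 min⁻¹, now above the side constant, so I expect target to lead at the start of that flask. At its end that flask computes to less target, 49.4 %, than side product, 50.6 %.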